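The constants are given at 70 °C, and the same charge runs for 6.0 min at each temperature set out below.

    intermediate → target (k1 = 0.0483 min⁻¹, Ea1 = 99.0 kJ mol⁻¹)
    starting material ⇌ intermediate (K2 = 1.76, k2 = 0.254 min⁻¹, Ea2 = 88.0 kJ mol⁻¹, ΔH2 = −57.0 kJ mol⁻¹)
    starting material → side product (k3 = 0.0379 min⁻¹, Ea3 = 101 kJ mol⁻¹)
    solid substrate ⇌ starting material, rate k4*(cs4 - [starting material]) while solid is left; crystals form when [starting material] > cs4 (cs4 = 26 mM, k4 = 0.0287 min⁻¹)
    starting material → target (k5 = 0.0824 min⁻¹, Ea5 = 90.0 kJ mol⁻¹)
    (constants at 70 °C)

| flask | solid substrate | temperature | time |
|---|---|---|---|
| blue | 0.045 M | 20 °C | 6.0 min |
| red | 0.045 M | −5 °C | 6.0 min |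
| grey | 0.045 M | 70 °C | 6.0 min |
| ochre | 0.045 M | 45 °C | 6.0 min |

1. the best flask by share of target in all that became target or side product; "all alike" if 1.5 percentage points covers them all (blue / red / grey / ochre / all alike)
2. share of target in all that became target or side product, blue
3. share of target in all that became target or side product, red
4. share of target in all that became target or side product, grey
5. share of target in all that became target or side product, ochre

- solid, in amounts per volume of the solution: solid substrate
- the list of constants is for 70 °C, to be carried to other temperatures by the activation energies and enthalpies
- at the start none of the solid substrate is in solution
- what has only dissolved of solid substrate counts as not reacted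

The run starts at the solid, so I follow it. In the first instants nothing is dissolved, and the solid feeds the solution at 0.0166 min⁻¹ as a fraction of the charge, towards a ceiling, the solubility, at 57.8% of the charge. Through the middle the feed sags slowly. If what dissolves stays in solution, the end stands at 9.14% of the charge, well below the ceiling, with 90.9% still solid.

What dissolves is starting material, and it can go straight to target or to side product. Both steps run in proportion to the same starting material, so at a fixed temperature their split does not depend on how much has dissolved. That lets me skip the amounts. The direct share is target's rate constant over the sum of target's and side product's, each carried to the flask's temperature; the ratio of the two is the usual selectivity factor. No step leads directly from the intermediate to side product, so any target arriving by the intermediate lifts the share, and the direct share is a floor.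

red: 86.5%

blue: 80.8%

ochre: 74.6%

grey: 68.5%

Now the side road. In red the exchange with the intermediate has a relaxation half-life of 253 h, far longer than the run, so red's floor is my figure for red. In blue the forward step to the intermediate has a rate constant of 0.00132 min⁻¹, and over the run that passes on 0.792%, hardly any of the dissolved material, so I put blue at its floor too. In grey the same exchange has a half-life of 1.74 min, shorter than the run, so grey will rise above its floor, and there my hand stops. Grey would need 18 percentage points above its floor to reach red; I bet on red.

The forecast names red, with blue 80.8%, red 86.5%, grey 73.2% (range 71.5% to 75%) and ochre 75%: "cooling favours target, which puts red on top". Its grey stands 4.7 points above my floor.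

The simulation gives red as best: blue 80.8%, red 86.5%, grey 73.2%, ochre 75.0%.

Red reads the same as its direct share of 86.5%, and grey stands 4.7 points above its floor of 68.5%. Yet red's share is a split of traces: at 6.00 min red holds 9.14% as starting material, target reads 0% and conversion 0%, while grey holds 1.71% as target. The neighbour, red repeated at −30 °C, has a direct share of 91.4%; it reads 91.4%, with 9.14% as starting material and >99.9% of the charge still there, solid or dissolved.

The numbers are invented; the run is a simulation.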